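**Plan**
Ring letters: A and E are the terminal 2,4,6-trioxygenated phenyl rings, B and D the pentasubstituted rings, C the central ring, and F the 3,4,5-trioxygenated phenoxy ring. In B and D, C1 bears ring A or E and C5 bears the ether oxygen to ring C.
Retrosynthesis: twelve O–H groups become O–CH3. The C5–C6 bond of ring B and of ring D is then cut, so each of these benzenes becomes a 2-pyrone. After that come the two biaryl bonds (pyrone C3–aryl), the two CH2–O bonds to ring C, and the ring C–O–ring F ether.
Enabling feature: in rings B and D the run C6(O)–C1(aryl)–C2(O)–C3(H)–C4(O) is the C2–C3–C4–C5–C6 chain of a 3-aryl-4-methoxy-2-pyrone. C5 lies between the oxygenated carbons C4 and C6 and is the 6-CH2 carbon of that pyrone, with the ether oxygen to ring C already attached.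
Forward: rings A, C, E and F are bought as arenes. F is joined to C, C is made a 1,3-diol, and two bromomethylpyrones from triacetic acid lactone are attached by SN2. A and E are added by a double Suzuki coupling, methoxide closes B and D together, and global demethylation ends the route.
Stereochemistry: none has to be set. The target has no stereocentre, and rings A and E are symmetric about their biaryl axes, so there are no atropisomers.

Key step: step 8

Remark: compounds 1, 5, 6 and 11 are taken as commercial.

Step 1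
Reactants: 1 4-hydroxy-6-methyl-2H-pyran-2-one (triacetic acid lactone)
Product: 2 4-methoxy-6-methyl-2H-pyran-2-one
Conditions: Me2SO4, K2CO3, acetone, reflux
Reagents that add atoms: dimethyl sulfate, COS(=O)(=O)OC
Why: Williamson-type O-methylation of the acidic vinylogous carboxylic acid OH with a hard methylating agent is the standard entry to 4-methoxy-2-pyrones, and the isomeric 2-methoxy-4-pyrone should be at most a minor, separable by-product.

Step 2
Reactants: 2 4-methoxy-6-methyl-2H-pyran-2-one
Product: 3 3-bromo-4-methoxy-6-methyl-2H-pyran-2-one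
Conditions: NBS, MeCN, rt, dark
Reagents that add atoms: N-bromosuccinimide, O=C1CCC(=O)N1Br
Why: Electrophilic substitution of 4-alkoxy-2-pyrones goes to C3, the enol-ether carbon next to the lactone carbonyl, so ionic bromination should install the coupling handle there and leave the methyl group alone.

Step 3
Reactants: 3 3-bromo-4-methoxy-6-methyl-2H-pyran-2-one
Product: 4 3-bromo-6-(bromomethyl)-4-methoxy-2H-pyran-2-one
Conditions: NBS (1.05 equiv), AIBN, PhCF3, 85 °C
Reagents that add atoms: N-bromosuccinimide, O=C1CCC(=O)N1Br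
Why: In this Wohl–Ziegler bromination C3 is already blocked and a radical chain runs in a non-polar solvent, so hydrogen abstraction should occur at the 6-methyl group, whose radical is delocalised over the pyrone diene.

Step 4
Reactants: 5 2,6-dibromo-4-methoxyphenol; 6 (3,4,5-trimethoxyphenyl)boronic acid
Product: 7 1,3-dibromo-5-methoxy-2-(3,4,5-trimethoxyphenoxy)benzene
Conditions: Cu(OAc)2, pyridine, 4 Å MS, CH2Cl2, dry air, rt
Reagents that add atoms: none
Why: The Chan–Lam–Evans O-arylation runs at room temperature, accepts acidic 2,6-dihalophenols and electron-rich arylboronic acids, and should leave both C–Br bonds intact for the next step.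

Step 5
Reactants: 7 1,3-dibromo-5-methoxy-2-(3,4,5-trimethoxyphenoxy)benzene
Product: 9 5-methoxy-2-(3,4,5-trimethoxyphenoxy)benzene-1,3-diol, via bis(pinacol boronate) 8 (not isolated)
Conditions: B2pin2, Pd(dppf)Cl2, KOAc, 1,4-dioxane, 90 °C; then 30% H2O2, 2 M NaOH, THF, 0 °C; 1 M HCl
Reagents that add atoms: bis(pinacolato)diboron, CC1(C)OB(OC1(C)C)B1OC(C)(C)C(C)(C)O1 (boron groups of 8 only); hydrogen peroxide, OO
Why: Double Miyaura borylation followed by peroxide oxidation (aryl shift from boron to oxygen) replaces each C–Br by C–OH at the same carbon, and each bromide has only one ortho substituent, which this sequence tolerates.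

Step 6
Reactants: 9 5-methoxy-2-(3,4,5-trimethoxyphenoxy)benzene-1,3-diol; 4 3-bromo-6-(bromomethyl)-4-methoxy-2H-pyran-2-one (2.2 equiv)
Product: 10 6,6'-{[5-methoxy-2-(3,4,5-trimethoxyphenoxy)-1,3-phenylene]bis(oxymethylene)}bis(3-bromo-4-methoxy-2H-pyran-2-one)
Conditions: K2CO3, acetone, reflux, Ar
Reagents that add atoms: none
Why: In this twofold Williamson ether synthesis (SN2) the primary, allylic-type bromide of 4 should react with the phenoxides far faster than the sp2 C3–Br bond, so the ether that will later be the crowded one is made while its carbon is still an open CH2.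

Step 7
Reactants: 10 bis(3-bromopyron-6-ylmethyl) ether of ring C; 11 (2,4,6-trimethoxyphenyl)boronic acid (4 equiv)
Product: 12 6,6'-{[5-methoxy-2-(3,4,5-trimethoxyphenoxy)-1,3-phenylene]bis(oxymethylene)}bis[4-methoxy-3-(2,4,6-trimethoxyphenyl)-2H-pyran-2-one]
Conditions: Pd(OAc)2, SPhos, K3PO4, toluene/H2O, 90 °C
Reagents that add atoms: none
Why: This twofold Suzuki–Miyaura coupling at the pyrone C3–Br bonds uses the bulky, electron-rich biarylphosphine that is standard for di-ortho-substituted partners, and it comes before step 8 because 3-halo-2-pyrones undergo Perkin-type ring contraction to furoates in alkoxide.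

Step 8
Reactants: 12 ring C bis(pyron-6-ylmethyl) ether carrying rings A, E and F
Product: 14 3,3'-{[5-methoxy-2-(3,4,5-trimethoxyphenoxy)-1,3-phenylene]bis(oxy)}bis(2',4',6,6'-tetramethoxybiphenyl-2,4-diol) (dodecamethyl ether of the target; 4-OH and 6-OH of rings B and D free), via bis(keto ester) 13 (not isolated)
Conditions: NaOMe (10 equiv), MeOH/1,4-dioxane, sealed tube, 150 °C, Ar; then 1 M HCl
Reagents that add atoms: sodium methoxide, C[O-].[Na+] (its methoxy groups sit in 13 only and leave again; 14 is an isomer of 12)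
Why: Methoxide adds to the lactone carbonyl (pyrone C2) of each arm and the C2–O1 bond breaks, giving methyl ester/ketone 13 as its enolate, with the ester and the CH2C(=O)CH2OAr chain held cis on the C3=C4 double bond inherited from the pyrone. Proton exchange in methanol makes the enolate at the CH2(OAr) carbon available (the aryloxy group acidifies it relative to the methyl group of the parent pyrone); this carbon attacks the ester, methoxide leaves, the C5–C6 bond of ring B or D forms, and the cyclohexenedione tautomerises to the arene, so that pyrone O1 and the carbonyl oxygen end as the 4-OH and 6-OH flanking the ether. The closest known reaction is the alkoxide-induced isomerisation of 6-alkyl-4-methoxy-2-pyrones to phloroglucinol monomethyl ethers, that is, lactone opening followed by an intramolecular Claisen (Dieckmann-type) condensation. Ring B and ring D each close in the 6-(enolendo)-exo-trig mode, which is favoured, and no stereocentre is formed. The step needs selectivity between the enolisable carbons of the ketone: pyrone C5 could only close a four-membered ring onto the ester and pyrone C3 bears no hydrogen, so only the CH2(OAr) carbon leads to a stable product. Aromatisation and deprotonation to the phenoxides take each closed ring out of the equilibria, and methoxide in methanol keeps any exchange at the ester or at the C4 methoxy group degenerate.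

Step 9
Reactants: 14 dodecamethyl ether of the target
Product: 15 3,3'-{[5-hydroxy-2-(3,4,5-trihydroxyphenoxy)-1,3-phenylene]bis(oxy)}bis(biphenyl-2,2',4,4',6,6'-hexol) (CNP0279880.0)
Conditions: BBr3 (excess), CH2Cl2, −78 °C to rt, Ar; then ice/H2O
Reagents that add atoms: none
Why: In this Lewis-acid ether cleavage BBr3 binds each methoxy oxygen and bromide attacks the methyl carbon by SN2, a path closed to diaryl ether and biaryl bonds, so only the twelve O–CH3 bonds should break.

**Compound list**
1 | 4-hydroxy-6-methyl-2H-pyran-2-one (triacetic acid lactone) | Cc1cc(O)cc(=O)o1 | starting material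
2 | 4-methoxy-6-methyl-2H-pyran-2-one | Cc1cc(OC)cc(=O)o1 | intermediate
3 | 3-bromo-4-methoxy-6-methyl-2H-pyran-2-one | Cc1cc(OC)c(Br)c(=O)o1 | intermediate
4 | 3-bromo-6-(bromomethyl)-4-methoxy-2H-pyran-2-one | BrCc1cc(OC)c(Br)c(=O)o1 | intermediate
5 | 2,6-dibromo-4-methoxyphenol | COc1cc(Br)c(O)c(Br)c1 | starting material
6 | (3,4,5-trimethoxyphenyl)boronic acid | COc1cc(B(O)O)cc(OC)c1OC | starting material
7 | 1,3-dibromo-5-methoxy-2-(3,4,5-trimethoxyphenoxy)benzene | COc1cc(Br)c(Oc2cc(OC)c(OC)c(OC)c2)c(Br)c1 | intermediate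
8 | 2,2'-[5-methoxy-2-(3,4,5-trimethoxyphenoxy)-1,3-phenylene]bis(4,4,5,5-tetramethyl-1,3,2-dioxaborolane) | COc1cc(B2OC(C)(C)C(C)(C)O2)c(Oc2cc(OC)c(OC)c(OC)c2)c(B2OC(C)(C)C(C)(C)O2)c1 | intermediate
9 | 5-methoxy-2-(3,4,5-trimethoxyphenoxy)benzene-1,3-diol | COc1cc(O)c(Oc2cc(OC)c(OC)c(OC)c2)c(O)c1 | intermediate
10 | 6,6'-{[5-methoxy-2-(3,4,5-trimethoxyphenoxy)-1,3-phenylene]bis(oxymethylene)}bis(3-bromo-4-methoxy-2H-pyran-2-one) | COc1cc(OCc2cc(OC)c(Br)c(=O)o2)c(Oc2cc(OC)c(OC)c(OC)c2)c(OCc2cc(OC)c(Br)c(=O)o2)c1 | intermediate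
11 | (2,4,6-trimethoxyphenyl)boronic acid | COc1cc(OC)c(B(O)O)c(OC)c1 | starting material
12 | 6,6'-{[5-methoxy-2-(3,4,5-trimethoxyphenoxy)-1,3-phenylene]bis(oxymethylene)}bis[4-methoxy-3-(2,4,6-trimethoxyphenyl)-2H-pyran-2-one] | COc1cc(OCc2cc(OC)c(-c3c(OC)cc(OC)cc3OC)c(=O)o2)c(Oc2cc(OC)c(OC)c(OC)c2)c(OCc2cc(OC)c(-c3c(OC)cc(OC)cc3OC)c(=O)o2)c1 | intermediate
13 | dimethyl (2E,2'E)-6,6'-{[5-methoxy-2-(3,4,5-trimethoxyphenoxy)-1,3-phenylene]bis(oxy)}bis[3-methoxy-5-oxo-2-(2,4,6-trimethoxyphenyl)hex-2-enoate] (ester carbon and C4H2 cis) | COc1cc(OCC(=O)C\C(OC)=C(/C(=O)OC)c2c(OC)cc(OC)cc2OC)c(Oc2cc(OC)c(OC)c(OC)c2)c(OCC(=O)C\C(OC)=C(/C(=O)OC)c2c(OC)cc(OC)cc2OC)c1 | intermediate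
14 | 3,3'-{[5-methoxy-2-(3,4,5-trimethoxyphenoxy)-1,3-phenylene]bis(oxy)}bis(2',4',6,6'-tetramethoxybiphenyl-2,4-diol) | COc1cc(Oc2c(O)cc(OC)c(-c3c(OC)cc(OC)cc3OC)c2O)c(Oc2cc(OC)c(OC)c(OC)c2)c(Oc2c(O)cc(OC)c(-c3c(OC)cc(OC)cc3OC)c2O)c1 | intermediate
15 | 3,3'-{[5-hydroxy-2-(3,4,5-trihydroxyphenoxy)-1,3-phenylene]bis(oxy)}bis(biphenyl-2,2',4,4',6,6'-hexol) | Oc1cc(O)c(-c2c(O)cc(O)c(Oc3cc(O)cc(Oc4c(O)cc(O)c(-c5c(O)cc(O)cc5O)c4O)c3Oc3cc(O)c(O)c(O)c3)c2O)c(O)c1 | target

**Total step count:** 9
**Longest linear sequence:** 7 steps (1, 2, 3, 6, 7, 8, 9)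

**Steps most likely to fail**

Step 8.
- What may go wrong: the opened arms may not close, because the ester is a hindered, electron-rich acceptor next to a di-ortho-substituted aryl group. Retro-Claisen cleavage of the aryloxymethyl ketone by methoxide could then overtake the double condensation, as could closure of only one arm.
- Fallback: the ring construction is given up and the two ethers between ring C and rings B and D are made by Ullmann ether synthesis, setting out from diol 9.
- Boronic acid 11 is coupled with commercial 2-bromo-1,3,5-trimethoxybenzene (Pd(OAc)2, SPhos, K3PO4, toluene, 100 °C) to give 2,2',4,4',6,6'-hexamethoxybiphenyl F1.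
- One equivalent of N-iodosuccinimide in MeCN should give 3-iodo-2,2',4,4',6,6'-hexamethoxybiphenyl F2, and unreacted F1 is recycled.
- Two equivalents of F2 are condensed with 9 (CuI, picolinic acid, K3PO4, DMSO, 110 °C) to give the hexadecamethyl ether of the target F3.
- BBr3 under the conditions of step 9 cleaves all sixteen methyl ethers, and the route is rejoined at target 15.

Step 7.
- What may go wrong: protodeboronation of the di-ortho-methoxy boronic acid may outrun transmetalation at the hindered pyrone C3, so the coupling could stall after one arm. Zerovalent palladium may also ionise the pyronylmethyl aryl ether.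
- Fallback: the biaryl bond is made first, on the small pyrone and with a zinc nucleophile, and the ethers are formed afterwards. It sets out from dibromide 4.
- KOAc in DMF replaces the primary bromide and gives (5-bromo-4-methoxy-6-oxo-6H-pyran-2-yl)methyl acetate F4.
- 1,3,5-Trimethoxybenzene is lithiated (n-BuLi, THF, 0 °C) and transmetalated with ZnCl2 to chloro(2,4,6-trimethoxyphenyl)zinc F5.
- Negishi coupling of F5 with F4 (Pd(OAc)2, SPhos, THF, 60 °C) should give [4-methoxy-6-oxo-5-(2,4,6-trimethoxyphenyl)-6H-pyran-2-yl]methyl acetate F6.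
- Catalytic K2CO3 in MeOH at 0 °C frees 6-(hydroxymethyl)-4-methoxy-3-(2,4,6-trimethoxyphenyl)-2H-pyran-2-one F7.
- A double Mitsunobu reaction of F7 with diol 9 (PPh3, DIAD, THF, 0 °C to rt) comes back to the route at 12.

Step 9.
- What may go wrong: cleavage of the twelve ethers may stay incomplete and give a spread of partial methyl ethers. The free polyphenol may also be lost through air oxidation and irreversible adsorption during chromatography.
- Fallback: purification is moved to a protected stage, setting out from 14.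
- The crude BBr3 product (crude 15) is acetylated at once (Ac2O, pyridine, rt) to the hexadecaacetate of the target F8.
- F8 can be chromatographed or crystallised on normal silica, and under-demethylated fractions are separated and resubmitted to BBr3.
- Acid-catalysed methanolysis (catalytic HCl from AcCl in degassed MeOH, rt) leaves only volatile by-products and returns to 15 on evaporation.

**Further compounds**
F1 | step 8 | 2,2',4,4',6,6'-hexamethoxybiphenyl | COc1cc(OC)c(-c2c(OC)cc(OC)cc2OC)c(OC)c1
F2 | step 8 | 3-iodo-2,2',4,4',6,6'-hexamethoxybiphenyl | COc1cc(OC)c(-c2c(OC)cc(OC)c(I)c2OC)c(OC)c1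
F3 | step 8 | hexadecamethyl ether of the target | COc1cc(OC)c(-c2c(OC)cc(OC)c(Oc3cc(OC)cc(Oc4c(OC)cc(OC)c(-c5c(OC)cc(OC)cc5OC)c4OC)c3Oc3cc(OC)c(OC)c(OC)c3)c2OC)c(OC)c1
F4 | step 7 | (5-bromo-4-methoxy-6-oxo-6H-pyran-2-yl)methyl acetate | CC(=O)OCc1cc(OC)c(Br)c(=O)o1
F5 | step 7 | chloro(2,4,6-trimethoxyphenyl)zinc | COc1cc(OC)c([Zn]Cl)c(OC)c1
F6 | step 7 | [4-methoxy-6-oxo-5-(2,4,6-trimethoxyphenyl)-6H-pyran-2-yl]methyl acetate | CC(=O)OCc1cc(OC)c(-c2c(OC)cc(OC)cc2OC)c(=O)o1
F7 | step 7 | 6-(hydroxymethyl)-4-methoxy-3-(2,4,6-trimethoxyphenyl)-2H-pyran-2-one | OCc1cc(OC)c(-c2c(OC)cc(OC)cc2OC)c(=O)o1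
F8 | step 9 | hexadecaacetate of the target | CC(=O)Oc1cc(OC(C)=O)c(-c2c(OC(C)=O)cc(OC(C)=O)c(Oc3cc(OC(C)=O)cc(Oc4c(OC(C)=O)cc(OC(C)=O)c(-c5c(OC(C)=O)cc(OC(C)=O)cc5OC(C)=O)c4OC(C)=O)c3Oc3cc(OC(C)=O)c(OC(C)=O)c(OC(C)=O)c3)c2OC(C)=O)c(OC(C)=O)c1
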